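**Retrosynthetic overview**
1. Phyltetralin 8 ⇒ acid-triggered ring expansion (C–C protonolysis, then Friedel–Crafts closure) of the C2-symmetric all-trans cyclobutane 7. The six-membered carbocycle is formed last; C1 is set here.
2. 7 ⇒ enantioselective head-to-head radical-cation [2+2] homodimerisation of the (E)-cinnamyl methyl ether 6. The cyclobutane is formed first; this sets C2 and C3 of the target.
3. 6 ⇒ 4-bromoveratrole 3 + 3-methoxyprop-1-yne 4 (one-pot hydroboration/Suzuki coupling).
4. 3 ⇒ veratrole 2 ⇒ catechol 1 + MeI.

Assumption: the sense of induction of the chiral anion in step 4 cannot be predicted, so the IDPi enantiomer that gives (1R,2R,3S,4S)-7 is fixed in a first screen (7 is carried to 8 and compared chiroptically with authentic phyltetralin).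

**Step 1**
Reactants: 1 catechol (benzene-1,2-diol)
Product: 2 veratrole (1,2-dimethoxybenzene)
Conditions: MeI (2.5 equiv), K2CO3 (3 equiv), acetone, reflux, N2
Reagents that add atoms: iodomethane, CI
Why: Double Williamson O-methylation of the catecholate; no stereocentre is involved.

**Step 2**
Reactants: 2 veratrole
Product: 3 4-bromo-1,2-dimethoxybenzene
Conditions: NBS (1.0 equiv), MeCN, 0 °C to rt
Reagents that add atoms: N-bromosuccinimide, O=C1CCC(=O)N1Br
Why: Electrophilic aromatic bromination goes para to a methoxy group (C4) and stops cleanly at the monobromide.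

**Step 3**
Reactants: 4 3-methoxyprop-1-yne (methyl propargyl ether); 3 4-bromo-1,2-dimethoxybenzene
Product: 6 (E)-1,2-dimethoxy-4-(3-methoxyprop-1-en-1-yl)benzene, via (E)-3-methoxyprop-1-enylboronic acid pinacol ester 5 (not isolated)
Conditions: 4 (1.2 equiv), HBpin (1.25 equiv), Cp2Zr(H)Cl (5 mol%), Et3N (10 mol%), neat, sealed, 60 °C; then 3 (1.0 equiv), Pd(dppf)Cl2 (3 mol%), K3PO4 (3 equiv), THF/H2O 5:1, 65 °C
Reagents that add atoms: pinacolborane, CC1(C)OBOC1(C)C (its boryl group sits in 5 and is lost again on coupling)
Why: Zr–H-catalysed syn-hydroboration of the terminal alkyne gives only the (E)-alkenylboronate, and the Suzuki–Miyaura coupling transfers the alkenyl group with retention of geometry.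

**Step 4**
Reactants: 6 (E)-1,2-dimethoxy-4-(3-methoxyprop-1-en-1-yl)benzene (two molecules)
Product: 7 (1R,2R,3S,4S)-1,2-bis(3,4-dimethoxyphenyl)-3,4-bis(methoxymethyl)cyclobutane (all-trans, C2-symmetric; each aryl is trans to the neighbouring aryl and to the neighbouring CH2OMe)
Conditions: thioxanthylium photocatalyst paired with a confined chiral imidodiphosphorimidate (IDPi) anion (2 mol%), CH2Cl2, 0.3 M, −40 °C, green LEDs (525 nm); recrystallise 7 to raise the ee
Reagents that add atoms: none
Why: Proposed new method: the excited thioxanthylium cation oxidises the electron-rich styrene 6 to its radical cation, which stays ion-paired with the chiral IDPi anion; a second molecule of 6 adds β-carbon to β-carbon inside the anion pocket, and this bond sets C3 and C4 of 7 (C3 and C2 of the target) in absolute terms; the 1,4-distonic radical cation then closes to the thermodynamically preferred all-trans cyclobutane and passes its hole on to fresh 6; the closest known reaction types are the racemic radical-cation [2+2] homodimerisation of anethole-type styrenes and the asymmetric counteranion-directed photoredox [2+2] heterodimerisation of such styrenes.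

**Step 5**
Reactants: 7 (1R,2R,3S,4S)-1,2-bis(3,4-dimethoxyphenyl)-3,4-bis(methoxymethyl)cyclobutane
Product: 8 phyltetralin, (1R,2S,3S)-1-(3,4-dimethoxyphenyl)-6,7-dimethoxy-2,3-bis(methoxymethyl)-1,2,3,4-tetrahydronaphthalene
Conditions: TfOH (10 mol%), HFIP/CH2Cl2 1:4, 0.02 M, 0 °C to rt; NaHCO3 quench
Reagents that add atoms: none
Why: Proposed new method: the strained (about 26 kcal/mol), doubly benzylic C1–C2 bond of 7, flanked by two 4-alkoxyaryl donors, is cleaved by protonation so that one benzylic carbon becomes the C4 methylene and the other a 3,4-dimethoxybenzyl cation (both modes are equivalent by C2 symmetry); this cation is captured by the position para to OMe on the neighbouring veratryl ring (intramolecular Friedel–Crafts alkylation) through a chair-like transition state with the aryl and both CH2OMe groups equatorial, which sets C1 as 1R, trans to C2, while C4 and C3 of 7 are carried over untouched as C2 and C3 of 8 (cyclobutane to tetralin ring expansion); the closest known reaction types are the TfOH/HFIP protonolytic ring-opening hydroarylation of arylcyclopropanes, the acid-mediated cyclisation of 4-aryl-1-arylbutyl cations to trans-aryltetralins, and the radical-cation rearrangement of 1,2-diarylcyclobutanes to 1-aryltetralins.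

**Compound list**
1 | catechol (benzene-1,2-diol) | Oc1ccccc1O | starting material
2 | veratrole (1,2-dimethoxybenzene) | COc1ccccc1OC | intermediate
3 | 4-bromo-1,2-dimethoxybenzene | COc1ccc(Br)cc1OC | intermediate
4 | 3-methoxyprop-1-yne (methyl propargyl ether) | COCC#C | starting material
5 | 2-[(E)-3-methoxyprop-1-en-1-yl]-4,4,5,5-tetramethyl-1,3,2-dioxaborolane ((E)-3-methoxyprop-1-enylboronic acid pinacol ester) | COC/C=C/B1OC(C)(C)C(C)(C)O1 | intermediate
6 | (E)-1,2-dimethoxy-4-(3-methoxyprop-1-en-1-yl)benzene | COC/C=C/c1ccc(OC)c(OC)c1 | intermediate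
7 | (1R,2R,3S,4S)-1,2-bis(3,4-dimethoxyphenyl)-3,4-bis(methoxymethyl)cyclobutane | COC[C@H]1[C@H](c2ccc(OC)c(OC)c2)[C@@H](c2ccc(OC)c(OC)c2)[C@@H]1COC | intermediate
8 | phyltetralin, (1R,2S,3S)-1-(3,4-dimethoxyphenyl)-6,7-dimethoxy-2,3-bis(methoxymethyl)-1,2,3,4-tetrahydronaphthalene | COC[C@H]1Cc2cc(OC)c(OC)cc2[C@@H](c2ccc(OC)c(OC)c2)[C@@H]1COC | target

**Totals**
Total step count: 5. Longest linear sequence: 5 steps (1 → 2 → 3 → 6 → 7 → 8); 4 is bought and enters in step 3.

**Three steps most likely to fail**

Step 5 (proposed new ring expansion). Risks: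
- protonolysis of the cyclobutane may be slow;
- the C1–C4 bond may be protonated instead of C1–C2;
- the cation may lose a proton before closing, which would epimerise C2;
- a CH2OMe oxygen may trap the cation as a tetrahydrofuran by-product.

Fallback with known chemistry, setting out from 7: reductive cleavage of the strained doubly benzylic C1–C2 bond with Li in NH3/THF at −78 °C (NH4Cl quench) gives (2S,3S)-1,4-bis(3,4-dimethoxyphenyl)-2,3-bis(methoxymethyl)butane F1, which keeps both stereocentres of 7. DDQ (1.05 equiv) in TFA/CH2Cl2 at 0 °C then abstracts a benzylic hydride and the cation closes onto the other ring. This is the known oxidative cyclisation of dibenzylbutane lignans to trans-aryltetralins, and it comes back to the route at 8.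

Step 4 (proposed new asymmetric homodimerisation). Risks:
- insufficient ee;
- loss of material by cycloreversion when the product is oxidised;
- partial direct formation of tetralin.

Fallback with known chemistry, setting out from 6: racemic radical-cation [2+2] homodimerisation with an achiral photo-oxidant (a triarylpyrylium tetrafluoroborate with an arene electron relay, visible light) gives 7 together with its mirror image (1S,2S,3R,4R)-1,2-bis(3,4-dimethoxyphenyl)-3,4-bis(methoxymethyl)cyclobutane F2. Preparative chiral SFC removes F2 and the route is rejoined at 7.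

Step 3 (one-pot hydroboration/Suzuki). Risks:
- the alkyne is volatile;
- the alkenylboronate may protodeboronate;
- traces of the Z isomer may form.

Fallback, setting out from 3: Heck reaction with methyl acrylate (Pd(OAc)2, P(o-tol)3, K2CO3, DMF, 110 °C) gives methyl (E)-3-(3,4-dimethoxyphenyl)prop-2-enoate F3. DIBAL-H (CH2Cl2, −78 °C) gives (E)-3-(3,4-dimethoxyphenyl)prop-2-en-1-ol F4. O-Methylation with NaH/MeI in THF comes back to the route at 6.

**Further compounds**
F1 | step 5 | (2S,3S)-1,4-bis(3,4-dimethoxyphenyl)-2,3-bis(methoxymethyl)butane | COC[C@@H](Cc1ccc(OC)c(OC)c1)[C@@H](COC)Cc1ccc(OC)c(OC)c1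
F2 | step 4 | (1S,2S,3R,4R)-1,2-bis(3,4-dimethoxyphenyl)-3,4-bis(methoxymethyl)cyclobutane | COC[C@@H]1[C@@H](c2ccc(OC)c(OC)c2)[C@H](c2ccc(OC)c(OC)c2)[C@H]1COC
F3 | step 3 | methyl (E)-3-(3,4-dimethoxyphenyl)prop-2-enoate | COC(=O)/C=C/c1ccc(OC)c(OC)c1
F4 | step 3 | (E)-3-(3,4-dimethoxyphenyl)prop-2-en-1-ol | OC/C=C/c1ccc(OC)c(OC)c1
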